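**Retrosynthetic overview**

- The strategy rests on ring B (C3a–C4–C5–C6–C7–C7a): quaternary C3a lies para to the C6 carbonyl of a cross-conjugated dienone, so without the O1–C7a bond and the C5 methoxy group the arms C4=C5 and C7=C7a are identical and C3a is prochiral.
- The C5 methoxy group is removed last (epoxide of C4=C5, methoxide opening, dehydration), then the C7=C7a double bond (dehydrogenation of the cis-fused enone).
- O1–C7a is cut by a retro-oxa-Michael step to a 4-allyl-4-(1-aryl-1-hydroxypropan-2-yl)cyclohexa-2,5-dienone; ring A (tetrahydrofuran) is therefore formed second, ring B first.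
- Ring B comes from an α-allyl aldehyde and methyl vinyl ketone (Robinson annulation), followed by dehydrogenation to the dienone.
- The aldehyde comes from anti-crotylboration of 3,4,5-trimethoxybenzaldehyde (sets C2 and C3), hydroboration–oxidation and α-allylation.

Key step: step 9

Assumption: the (S)-phosphoric acid in step 1 is taken to deliver the crotyl group to the Si face of the aldehyde (the usual sense for aryl aldehydes). The enantiomer of TRIP in step 9 is chosen so that it is matched to the required arm.

**Route**

Step 1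
Reactants: 1 3,4,5-trimethoxybenzaldehyde; 2 (E)-crotylboronic acid pinacol ester
Product: 3 (1S,2S)-2-methyl-1-(3,4,5-trimethoxyphenyl)but-3-en-1-ol (anti)
Conditions: (S)-TRIP [(S)-3,3'-bis(2,4,6-triisopropylphenyl)-1,1'-binaphthyl-2,2'-diyl hydrogen phosphate] (5 mol%), toluene, −30 °C; aqueous work-up
Reagents that add atoms: none
Why: Phosphoric-acid-catalysed crotylboration runs through a closed chair transition state, so the (E)-geometry of 2 gives the anti C1/C2 pair and the chiral acid, bound to the boronate oxygen and the formyl hydrogen, selects the aldehyde face, which sets both stereocentres as (1S,2S).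

Step 2
Reactants: 3 (1S,2S)-2-methyl-1-(3,4,5-trimethoxyphenyl)but-3-en-1-ol
Product: 4 tert-butyl(dimethyl){[(1S,2S)-2-methyl-1-(3,4,5-trimethoxyphenyl)but-3-en-1-yl]oxy}silane
Conditions: TBSOTf, 2,6-lutidine, CH2Cl2, 0 °C
Reagents that add atoms: tert-butyldimethylsilyl triflate, CC(C)(C)[Si](C)(C)OS(=O)(=O)C(F)(F)F
Why: Silylation of the hindered benzylic carbinol with the silyl triflate masks the hydroxyl, so that the later γ-oxygenated aldehyde cannot form a lactol and the oxygen cannot add to the dienone before step 9; no stereocentre is touched.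

Step 3
Reactants: 4 silyl ether
Product: 5 (3S,4S)-4-[(tert-butyldimethylsilyl)oxy]-3-methyl-4-(3,4,5-trimethoxyphenyl)butan-1-ol
Conditions: 9-BBN (9-borabicyclo[3.3.1]nonane), THF, 0 °C to rt; then NaOH (aq), H2O2, 0 °C
Reagents that add atoms: hydrogen peroxide, OO
Why: Hydroboration–oxidation with the bulky dialkylborane places boron on the terminal carbon of the monosubstituted alkene and oxidation gives the primary alcohol, leaving both stereocentres untouched.

Step 4
Reactants: 5 primary alcohol
Product: 6 (3S,4S)-4-[(tert-butyldimethylsilyl)oxy]-3-methyl-4-(3,4,5-trimethoxyphenyl)butanal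
Conditions: TEMPO (10 mol%), PhI(OAc)2, CH2Cl2, rt
Reagents that add atoms: none
Why: Oxoammonium-mediated oxidation stops at the aldehyde under nearly neutral conditions, and the methyl-bearing stereocentre is β to the new carbonyl and cannot epimerise.

Step 5
Reactants: 6 aldehyde; 7 allyl acetate
Product: 8 2-{(1S,2S)-1-[(tert-butyldimethylsilyl)oxy]-1-(3,4,5-trimethoxyphenyl)propan-2-yl}pent-4-enal (both C2 epimers)
Conditions: 7 (1.1 equiv), Pd(PPh3)4 (5 mol%), pyrrolidine (30 mol%), DMSO, rt
Reagents that add atoms: none
Why: In this Tsuji–Trost allylation under enamine catalysis the catalytic pyrrolidine enamine of 6 captures the π-allyl complex of divalent palladium formed from 7 and zerovalent palladium; the β-branch slows a second allylation, and the new α-centre may form as a mixture because it is erased in step 7.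

Step 6
Reactants: 8 α-allyl aldehyde; 9 methyl vinyl ketone
Product: 11 4-allyl-4-{(1S,2S)-1-[(tert-butyldimethylsilyl)oxy]-1-(3,4,5-trimethoxyphenyl)propan-2-yl}cyclohex-2-en-1-one (both C4 epimers), via keto-aldehyde Michael adduct 10 (not isolated)
Conditions: 9 (1.5 equiv), KOH (0.2 equiv), EtOH, 0 °C to rt, then 60 °C
Reagents that add atoms: none
Why: In this Robinson annulation the aldehyde enolate adds to 9 to build the quaternary carbon, and the methyl ketone of 10 then condenses with the now non-enolisable aldehyde (aldol condensation) to close ring B as the 4,4-disubstituted cyclohexenone.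

Step 7
Reactants: 11 cyclohexenone
Product: 13 4-allyl-4-{(1S,2S)-1-[(tert-butyldimethylsilyl)oxy]-1-(3,4,5-trimethoxyphenyl)propan-2-yl}cyclohexa-2,5-dien-1-one, via trimethylsilyl dienol ether 12 (not isolated)
Conditions: LiN(i-Pr)2, TMSCl, THF, −78 °C; then IBX·MPO (2-iodoxybenzoic acid–4-methoxypyridine N-oxide complex), DMSO, rt
Reagents that add atoms: none
Why: Kinetic deprotonation at C6 and silylation give the 2-silyloxy diene, which the iodoxy reagent dehydrogenates at room temperature to the cross-conjugated dienone (silyl enol ether dehydrogenation); this method is chosen because quinone oxidants would attack the electron-rich benzylic ether and Pd(OAc)2 could insert the 1,3-related allyl alkene into its enolate, and with both arms now identical the quaternary carbon is no longer a stereocentre, so the epimer mixture converges.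

Step 8
Reactants: 13 silyl-protected dienone
Product: 14 4-allyl-4-[(1S,2S)-1-hydroxy-1-(3,4,5-trimethoxyphenyl)propan-2-yl]cyclohexa-2,5-dien-1-one
Conditions: HF·pyridine, pyridine, THF, 0 °C to rt; NaHCO3 work-up at 0 °C
Reagents that add atoms: none
Why: Buffered hydrogen fluoride cleaves the Si–O bond without ever forming a free alkoxide, so the hydroxy dienone should be isolable before any uncatalysed closure; the stereocentres are untouched.

Step 9
Reactants: 14 hydroxy dienone
Product: 15 (2S,3S,3aS,7aS)-3a-allyl-3-methyl-2-(3,4,5-trimethoxyphenyl)-3,3a,7,7a-tetrahydro-1-benzofuran-6(2H)-one (cis ring fusion; methyl cis to allyl, aryl trans to methyl)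
Conditions: TRIP (10 mol%, matched enantiomer), 4 Å molecular sieves, toluene, rt
Reagents that add atoms: none
Why: The phosphoric acid acts bifunctionally, its P=O oxygen accepting a hydrogen bond from the C2 hydroxyl while its acidic proton activates the C6 carbonyl, so that the oxygen adds to C7a of one enone arm and the dienol so formed is protonated at C7 (intramolecular oxa-Michael addition). The closest known reaction type is the desymmetrising oxa-Michael cyclisation of 4-(hydroxyalkyl)cyclohexa-2,5-dienones under chiral phosphoric acid or base catalysis. Ring A (O1–C2–C3–C3a–C7a) closes in the 5-exo-trig mode. C7a follows from the tether, because the two-atom link can deliver O1 only to the face of ring B that carries the side chain, which makes the fusion cis; C3a becomes a stereocentre through the choice of arm, which is governed by the (1S,2S) side chain together with the matched acid. The step needs closure on the arm that leaves the C3 methyl cis to the allyl group (3aS,7aS in 15) and not on the other arm. In the substrate this is secured by the fixed anti C2/C3 pair, which in that closure turns the C3 hydrogen and not the methyl group toward the remaining vinyl arm on the concave side of the new bicycle; this bias alone is expected to be modest and the acid is chosen to reinforce it.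

Step 10
Reactants: 15 cis-fused enone
Product: 17 (2S,3S,3aS)-3a-allyl-3-methyl-2-(3,4,5-trimethoxyphenyl)-3,3a-dihydro-1-benzofuran-6(2H)-one, via trimethylsilyl dienol ether 16 (not isolated)
Conditions: LiN(SiMe3)2, TMSCl (present from the start), THF, −78 °C; then IBX·MPO, DMSO, rt
Reagents that add atoms: none
Why: C6 is flanked by the vinylic C5 and by C7H2, so enolisation can only go to C7; trapping by TMSCl at −78 °C prevents β-elimination of O1 (which would reopen ring A and let the arms exchange), and the iodoxy reagent then removes the C7a hydrogen from the planar enol ether with no syn requirement to give the vinylogous ester (silyl enol ether dehydrogenation), deleting the C7a stereocentre on purpose.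

Step 11
Reactants: 17 dienone
Product: 18 (2S,3S,3aR)-3a-allyl-4,5-epoxy-3-methyl-2-(3,4,5-trimethoxyphenyl)-3,3a,4,5-tetrahydro-1-benzofuran-6(2H)-one (either epoxide face)
Conditions: t-BuOOH (in decane), DBU, CH2Cl2, 0 °C to rt
Reagents that add atoms: tert-butyl hydroperoxide, CC(C)(C)OO
Why: In this Weitz–Scheffer nucleophilic epoxidation the peroxide anion adds to C4 of the plain enone arm and closes onto C5, while the C7=C7a arm is a vinylogous ester and the allyl and aryl π-systems are not electrophilic; the epoxide face does not matter because both new centres are erased in step 12.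

Step 12
Reactants: 18 epoxy ketone
Product: 19 (2S,3S,3aR)-3a-allyl-5-methoxy-3-methyl-2-(3,4,5-trimethoxyphenyl)-3,3a-dihydro-1-benzofuran-6(2H)-one (target, CNP0197140.2)
Conditions: NaOMe, MeOH, rt to 60 °C
Reagents that add atoms: sodium methoxide, [Na+].[O-]C
Why: In this base-mediated conversion of an epoxy ketone into an α-alkoxy enone, methoxide opens the epoxide at C5 (the carbonyl-activated α-carbon; C4 is neopentyl next to quaternary C3a) and E1cB loss of the C4 hydroxyl from the ketol gives the C4=C5 methoxy enone, with C2, C3 and C3a untouched.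

**Compound list**

1 | 3,4,5-trimethoxybenzaldehyde | COc1cc(C=O)cc(OC)c1OC | starting material
2 | (E)-crotylboronic acid pinacol ester | C/C=C/CB1OC(C)(C)C(C)(C)O1 | starting material
3 | (1S,2S)-2-methyl-1-(3,4,5-trimethoxyphenyl)but-3-en-1-ol | C=C[C@H](C)[C@H](O)c1cc(OC)c(OC)c(OC)c1 | intermediate
4 | tert-butyl(dimethyl){[(1S,2S)-2-methyl-1-(3,4,5-trimethoxyphenyl)but-3-en-1-yl]oxy}silane | C=C[C@H](C)[C@H](O[Si](C)(C)C(C)(C)C)c1cc(OC)c(OC)c(OC)c1 | intermediate
5 | (3S,4S)-4-[(tert-butyldimethylsilyl)oxy]-3-methyl-4-(3,4,5-trimethoxyphenyl)butan-1-ol | OCC[C@H](C)[C@H](O[Si](C)(C)C(C)(C)C)c1cc(OC)c(OC)c(OC)c1 | intermediate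
6 | (3S,4S)-4-[(tert-butyldimethylsilyl)oxy]-3-methyl-4-(3,4,5-trimethoxyphenyl)butanal | O=CC[C@H](C)[C@H](O[Si](C)(C)C(C)(C)C)c1cc(OC)c(OC)c(OC)c1 | intermediate
7 | allyl acetate | C=CCOC(C)=O | starting material
8 | 2-{(1S,2S)-1-[(tert-butyldimethylsilyl)oxy]-1-(3,4,5-trimethoxyphenyl)propan-2-yl}pent-4-enal, both C2 epimers | C=CCC(C=O)[C@H](C)[C@H](O[Si](C)(C)C(C)(C)C)c1cc(OC)c(OC)c(OC)c1 | intermediate
9 | methyl vinyl ketone | CC(=O)C=C | starting material
10 | 2-allyl-2-{(1S,2S)-1-[(tert-butyldimethylsilyl)oxy]-1-(3,4,5-trimethoxyphenyl)propan-2-yl}-5-oxohexanal, both C2 epimers | C=CCC(C=O)(CCC(C)=O)[C@H](C)[C@H](O[Si](C)(C)C(C)(C)C)c1cc(OC)c(OC)c(OC)c1 | intermediate (not isolated)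
11 | 4-allyl-4-{(1S,2S)-1-[(tert-butyldimethylsilyl)oxy]-1-(3,4,5-trimethoxyphenyl)propan-2-yl}cyclohex-2-en-1-one, both C4 epimers | C=CCC1(CCC(=O)C=C1)[C@H](C)[C@H](O[Si](C)(C)C(C)(C)C)c1cc(OC)c(OC)c(OC)c1 | intermediate
12 | {[4-allyl-4-{(1S,2S)-1-[(tert-butyldimethylsilyl)oxy]-1-(3,4,5-trimethoxyphenyl)propan-2-yl}cyclohexa-1,5-dien-1-yl]oxy}trimethylsilane, both C4 epimers | C=CCC1(CC=C(O[Si](C)(C)C)C=C1)[C@H](C)[C@H](O[Si](C)(C)C(C)(C)C)c1cc(OC)c(OC)c(OC)c1 | intermediate (not isolated)
13 | 4-allyl-4-{(1S,2S)-1-[(tert-butyldimethylsilyl)oxy]-1-(3,4,5-trimethoxyphenyl)propan-2-yl}cyclohexa-2,5-dien-1-one | C=CCC1(C=CC(=O)C=C1)[C@H](C)[C@H](O[Si](C)(C)C(C)(C)C)c1cc(OC)c(OC)c(OC)c1 | intermediate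
14 | 4-allyl-4-[(1S,2S)-1-hydroxy-1-(3,4,5-trimethoxyphenyl)propan-2-yl]cyclohexa-2,5-dien-1-one | C=CCC1(C=CC(=O)C=C1)[C@H](C)[C@H](O)c1cc(OC)c(OC)c(OC)c1 | intermediate (key-step precursor)
15 | (2S,3S,3aS,7aS)-3a-allyl-3-methyl-2-(3,4,5-trimethoxyphenyl)-3,3a,7,7a-tetrahydro-1-benzofuran-6(2H)-one | C=CC[C@@]12C=CC(=O)C[C@@H]1O[C@H](c1cc(OC)c(OC)c(OC)c1)[C@H]2C | intermediate (key-step product)
16 | (2S,3S,3aS,7aS)-3a-allyl-3-methyl-6-(trimethylsilyloxy)-2-(3,4,5-trimethoxyphenyl)-2,3,3a,7a-tetrahydro-1-benzofuran | C=CC[C@@]12C=CC(O[Si](C)(C)C)=C[C@@H]1O[C@H](c1cc(OC)c(OC)c(OC)c1)[C@H]2C | intermediate (not isolated)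
17 | (2S,3S,3aS)-3a-allyl-3-methyl-2-(3,4,5-trimethoxyphenyl)-3,3a-dihydro-1-benzofuran-6(2H)-one | C=CC[C@@]12C=CC(=O)C=C1O[C@H](c1cc(OC)c(OC)c(OC)c1)[C@H]2C | intermediate
18 | (2S,3S,3aR)-3a-allyl-4,5-epoxy-3-methyl-2-(3,4,5-trimethoxyphenyl)-3,3a,4,5-tetrahydro-1-benzofuran-6(2H)-one, either epoxide face | C=CC[C@@]12C3OC3C(=O)C=C1O[C@H](c1cc(OC)c(OC)c(OC)c1)[C@H]2C | intermediate
19 | (2S,3S,3aR)-3a-allyl-5-methoxy-3-methyl-2-(3,4,5-trimethoxyphenyl)-3,3a-dihydro-1-benzofuran-6(2H)-one | C=CC[C@@]12C=C(OC)C(=O)C=C1O[C@H](c1cc(OC)c(OC)c(OC)c1)[C@H]2C | target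

**Step count**

Total steps: 12. Longest linear sequence: 12 steps (1 to 19); 2, 7 and 9 enter as single building blocks.

**Steps most likely to fail**

1. Step 9. The two diastereotopic arms may be discriminated poorly, so that closure on the wrong arm competes. The fallback replaces catalyst-controlled kinetic selection by equilibration with separation and recycling. It sets out from 13: n-Bu4NF in THF removes the silyl group and the alkoxide closes in the same flask under reversible conditions to a mixture of 15 and the wrong-arm adduct (2S,3S,3aR,7aR)-3a-allyl-3-methyl-2-(3,4,5-trimethoxyphenyl)-3,3a,7,7a-tetrahydro-1-benzofuran-6(2H)-one F1. The two are separated by chromatography. F1 is then warmed with DBU in toluene, where retro-oxa-Michael opening to 14 and re-closure restore the mixture, which is separated again. The fallback comes back to the route at 15.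

2. Step 11. The peroxide anion may add too slowly to C4, which is neopentyl and belongs to an enone whose carbonyl is deactivated by the vinylogous ester oxygen, so that decomposition or attack at C7a takes over. The fallback oxygenates C5 while ring B is still a plain enone. It sets out from 15: t-BuOOH and DBU in CH2Cl2, kept cold and stopped early so that 15 does not exchange arms through 14, should give the 4,5-epoxide of 15 F2. NaOMe in MeOH then opens it at C5 and dehydrates to (2S,3S,3aR,7aS)-3a-allyl-5-methoxy-3-methyl-2-(3,4,5-trimethoxyphenyl)-3,3a,7,7a-tetrahydro-1-benzofuran-6(2H)-one F3. Any base-induced opening of ring A at this stage should re-close on the unsubstituted, more electrophilic arm and so restore the same compound. LiN(SiMe3)2 with TMSCl at −78 °C gives the trimethylsilyl dienol ether of F3 F4, and IBX·MPO in DMSO dehydrogenates it at C7/C7a. The fallback comes back to the route at 19.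

3. Step 6. Michael addition of the congested aldehyde enolate, whose α-carbon sits next to the branched C3 stereocentre, may be too slow, so that methyl vinyl ketone polymerises and the aldehyde degrades under hydroxide. The fallback changes the nucleophile from a base-generated enolate to a preformed neutral enamine (Stork enamine annulation). It sets out from 8: pyrrolidine with 4 Å molecular sieves in toluene gives the pyrrolidine enamine of 8 F5. F5 is treated with 9 in toluene (rt to reflux), then with AcOH, NaOAc and water at 60 °C, which hydrolyses the adduct to 10 and condenses it. The fallback comes back to the route at 11.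

**Further compounds**

F1 | step 9 | (2S,3S,3aR,7aR)-3a-allyl-3-methyl-2-(3,4,5-trimethoxyphenyl)-3,3a,7,7a-tetrahydro-1-benzofuran-6(2H)-one | C=CC[C@]12C=CC(=O)C[C@H]1O[C@H](c1cc(OC)c(OC)c(OC)c1)[C@H]2C
F2 | step 11 | 4,5-epoxide of 15 (either epoxide face, other centres as in 15) | C=CC[C@@]12C3OC3C(=O)C[C@@H]1O[C@H](c1cc(OC)c(OC)c(OC)c1)[C@H]2C
F3 | step 11 | (2S,3S,3aR,7aS)-3a-allyl-5-methoxy-3-methyl-2-(3,4,5-trimethoxyphenyl)-3,3a,7,7a-tetrahydro-1-benzofuran-6(2H)-one | C=CC[C@@]12C=C(OC)C(=O)C[C@@H]1O[C@H](c1cc(OC)c(OC)c(OC)c1)[C@H]2C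
F4 | step 11 | trimethylsilyl dienol ether of F3 (6-trimethylsilyloxy, C6=C7) | C=CC[C@@]12C=C(OC)C(O[Si](C)(C)C)=C[C@@H]1O[C@H](c1cc(OC)c(OC)c(OC)c1)[C@H]2C
F5 | step 6 | pyrrolidine enamine of 8 (either alkene geometry) | C=CCC(=CN1CCCC1)[C@H](C)[C@H](O[Si](C)(C)C(C)(C)C)c1cc(OC)c(OC)c(OC)c1
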